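**Plan**

- Rings: the upper flavanone has ring A (benzo ring with 5-OH and 7-OMe), ring C (pyranone) and ring B (anisole ring at C2). The lower flavanone has ring D (benzo ring), ring F (pyranone) and ring E (4-hydroxyphenyl at C2'').
- Cuts, in retrosynthetic order: the three benzyl ethers; the C2''–aryl bond (ring F is carried as a chromone); the O1–C8a and C4–C4a bonds of ring C together; the biaryl bond between ring B and ring D.
- Forward: ring F is closed as a chromone, iodinated at C6'' and joined by Suzuki coupling to a ring-B boronate carrying an (S)-3-hydroxypropanoate. Ring C is then annulated onto 3-(benzyloxy)-5-methoxybenzyne, followed by aryl addition to the chromone and hydrogenolysis.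
- Enabling feature: in ring A the ether oxygen O1 (on C8a) and the acyl carbon C4 (on C4a) sit on neighbouring carbons, C4a lies next to the C5 oxygen, and C7 bears OMe. This is the pattern left when an O–C2–C3–C4(=O) chain adds across a 3,5-dioxygenated benzyne, with the C5 oxygen steering O1 to C8a.
- Stereochemistry: C2 comes from asymmetric transfer hydrogenation of a β-keto ester (step 5) and passes through the annulation with its C–O bond intact. C2'' comes from ligand-controlled aryl addition to the chromone (step 13).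
- Helpers: O–SiMe3 (proton-free alkoxide source), the methyl ester (acyl donor), the chromone level of ring F (no acidic or epimerisable position during the annulation) and benzyl ethers; all are removed in steps 12–14.

Key step: step 12

Remark: the axis between ring B and ring D has no descriptor in the target and is taken as freely rotating, so no atropisomer control is planned.

**Route**

Step 1
Reactants: 1 5-methoxybenzene-1,3-diol
Product: 2 2-iodo-5-methoxybenzene-1,3-diol
Conditions: I2 (1.0 equiv), NaHCO3, H2O/THF, 0 °C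
Reagents that add atoms: iodine, II
Why: Electrophilic iodination of resorcinols with I2 in aqueous NaHCO3 goes to the carbon between the two hydroxyl groups, as known for resorcinol and its 5-alkyl homologues, and one equivalent at 0 °C should limit over-iodination.

Step 2
Reactants: 2 2-iodo-5-methoxybenzene-1,3-diol
Product: 3 3-(benzyloxy)-2-iodo-5-methoxyphenol
Conditions: BnBr (1.0 equiv), K2CO3, acetone, reflux
Reagents that add atoms: benzyl bromide, BrCc1ccccc1
Why: Williamson etherification of a symmetric diol with one equivalent of halide should give mainly the mono-ether, separable from the diether and recovered 2, and symmetry removes any regiochemical question.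

Step 3
Reactants: 3 3-(benzyloxy)-2-iodo-5-methoxyphenol
Product: 6 3-(benzyloxy)-5-methoxy-2-(trimethylsilyl)phenyl trifluoromethanesulfonate, via aryl trimethylsilyl ether 4 (not isolated), via lithium 2-silylphenolate 5 (not isolated)
Conditions: HMDS, THF, 65 °C, then evaporation; n-BuLi, THF, −78 °C; Tf2O, −78 °C to rt
Reagents that add atoms: hexamethyldisilazane, C[Si](C)(C)N[Si](C)(C)C; trifluoromethanesulfonic anhydride, O=S(=O)(OS(=O)(=O)C(F)(F)F)C(F)(F)F
Why: This is the standard one-pot route to ortho-silylaryl triflates (O-silylation, iodine–lithium exchange, retro-Brook shift of silicon from oxygen to carbon, triflation), and the iodine fixes silicon between the benzyloxy and the triflyloxy carbon.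

Step 4
Reactants: 7 1-(3-bromo-4-methoxyphenyl)ethan-1-one
Product: 8 methyl 3-(3-bromo-4-methoxyphenyl)-3-oxopropanoate
Conditions: NaH, (MeO)2CO, toluene, 100 °C; then aq. HCl
Reagents that add atoms: dimethyl carbonate, COC(=O)OC
Why: Claisen-type C-acylation of the ketone enolate with dimethyl carbonate, the product being held as its enolate until the acidic quench.

Step 5
Reactants: 8 methyl 3-(3-bromo-4-methoxyphenyl)-3-oxopropanoate
Product: 9 methyl (S)-3-(3-bromo-4-methoxyphenyl)-3-hydroxypropanoate
Conditions: RuCl[(S,S)-TsDPEN](p-cymene) (1 mol%), HCO2H/Et3N (5:2), DMF, 40 °C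
Reagents that add atoms: none
Why: Noyori–Ikariya asymmetric transfer hydrogenation of an aryl ketone, in which the (S,S)-catalyst should deliver hydride to the face giving the (S)-carbinol (same sense and same priority order as in the acetophenone series) while leaving the aryl bromide and the ester untouched.

Step 6
Reactants: 9 methyl (S)-3-(3-bromo-4-methoxyphenyl)-3-hydroxypropanoate
Product: 10 methyl (S)-3-hydroxy-3-[4-methoxy-3-(4,4,5,5-tetramethyl-1,3,2-dioxaborolan-2-yl)phenyl]propanoate
Conditions: B2pin2, PdCl2(dppf) (3 mol%), KOAc, 1,4-dioxane, 85 °C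
Reagents that add atoms: bis(pinacolato)diboron, CC1(C)OB(OC1(C)C)B1OC(C)(C)C(C)(C)O1
Why: Miyaura borylation of an aryl bromide, with KOAc too weak a base to harm the β-hydroxy ester or its stereocenter.

Step 7
Reactants: 11 1-(2,6-dihydroxy-4-methoxyphenyl)ethan-1-one
Product: 13 5-hydroxy-7-methoxy-4H-chromen-4-one, via enaminone 12 (not isolated)
Conditions: Me2NCH(OMe)2, toluene, 95 °C; then conc. HCl, CH2Cl2, 40 °C
Reagents that add atoms: N,N-dimethylformamide dimethyl acetal, COC(OC)N(C)C
Why: Enaminone chromone synthesis (condensation at the methyl ketone, then acid-promoted attack of an ortho-hydroxyl and loss of dimethylamine), in which the two equivalent hydroxyl groups allow only one chromone.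

Step 8
Reactants: 13 5-hydroxy-7-methoxy-4H-chromen-4-one
Product: 14 5-hydroxy-6-iodo-7-methoxy-4H-chromen-4-one
Conditions: BnNMe3·ICl2, CaCO3, CH2Cl2/MeOH, rt
Reagents that add atoms: benzyltrimethylammonium dichloroiodate, C[N+](C)(C)Cc1ccccc1.Cl[I-]Cl
Why: Electrophilic iodination with the dichloroiodate salt is directed by the free, chelated 5-hydroxyl to its ortho carbon C6, the selectivity established for 5-hydroxy-7-alkoxyflavones, leaving C8 free.

Step 9
Reactants: 14 5-hydroxy-6-iodo-7-methoxy-4H-chromen-4-one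
Product: 15 5-(benzyloxy)-6-iodo-7-methoxy-4H-chromen-4-one
Conditions: BnBr, K2CO3, DMF, 60 °C
Reagents that add atoms: benzyl bromide, BrCc1ccccc1
Why: Williamson etherification of the chelated, hindered 5-hydroxyl needs DMF and heat but only carbonate base, so the chromone ring should survive.

Step 10
Reactants: 15 5-(benzyloxy)-6-iodo-7-methoxy-4H-chromen-4-one; 10 methyl (S)-3-hydroxy-3-[4-methoxy-3-(4,4,5,5-tetramethyl-1,3,2-dioxaborolan-2-yl)phenyl]propanoate
Product: 16 methyl (S)-3-{3-[5-(benzyloxy)-7-methoxy-4-oxo-4H-chromen-6-yl]-4-methoxyphenyl}-3-hydroxypropanoate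
Conditions: Pd(OAc)2 (5 mol%), SPhos (10 mol%), K3PO4, toluene/H2O (10:1), 80 °C
Reagents that add atoms: none
Why: Suzuki–Miyaura coupling with the bulky dialkylbiarylphosphine SPhos, chosen because the iodide is flanked by two alkoxy groups and the boronate has an ortho-methoxy group, under a phosphate base mild enough for the ester, the carbinol and the chromone.

Step 11
Reactants: 16 methyl (S)-3-{3-[5-(benzyloxy)-7-methoxy-4-oxo-4H-chromen-6-yl]-4-methoxyphenyl}-3-hydroxypropanoate
Product: 17 methyl (S)-3-{3-[5-(benzyloxy)-7-methoxy-4-oxo-4H-chromen-6-yl]-4-methoxyphenyl}-3-[(trimethylsilyl)oxy]propanoate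
Conditions: TMSCl, imidazole, CH2Cl2, 0 °C; non-aqueous work-up
Reagents that add atoms: chlorotrimethylsilane, C[Si](C)(C)Cl
Why: Routine silylation of the secondary alcohol, which replaces the only O–H of the molecule by a fluoride-labile group without touching the stereocenter.

Step 12
Reactants: 17 methyl (S)-3-{3-[5-(benzyloxy)-7-methoxy-4-oxo-4H-chromen-6-yl]-4-methoxyphenyl}-3-[(trimethylsilyl)oxy]propanoate; 6 3-(benzyloxy)-5-methoxy-2-(trimethylsilyl)phenyl trifluoromethanesulfonate
Product: 19 (S)-5-(benzyloxy)-2-{3-[5-(benzyloxy)-7-methoxy-4-oxo-4H-chromen-6-yl]-4-methoxyphenyl}-7-methoxychroman-4-one, via 3-(benzyloxy)-5-methoxybenzyne 18 (not isolated)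
Conditions: 6 (1.5 equiv), KF (3 equiv), 18-crown-6 (3 equiv), THF, −20 °C to rt; pH 7 buffer quench
Reagents that add atoms: none
Why: Proposed new method: fluoride should strip Me3Si from the oxygen of 17 and convert 6 into aryne 18 by 1,2-elimination of Me3Si and triflate; the alkoxide oxygen then adds to the aryne carbon remote from OBn, the aryl anion formed next to OBn attacks the methyl ester through a six-membered transition state, and loss of methoxide (taken up by silicon) gives the chroman-4-one. The closest known reaction types are the annulation of arynes with methyl salicylates to xanthones (phenoxide addition, then acyl substitution by the aryl anion) and the formal insertion of arynes into the C–O bond of carboxylic acids; an aliphatic β-silyloxy ester as partner has not been shown. Ring C closes by O1–C8a bond formation followed by 6-exo-trig attack of C4a on the ester carbon C4. No stereocenter is made, and C2 keeps the (S) configuration of step 5 because none of its bonds is broken. The regioselectivity is secured by the benzyloxy group beside the triple bond (the nucleophile adds to the more distorted, more electrophilic carbon and the charge develops ortho to the inductively withdrawing oxygen), and acylation should win over protonation because the silyl ether leaves no O–H in the flask. Ring F is carried as a chromone because it then has neither an acidic α-hydrogen nor an epimerisable center under these conditions.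

Step 13
Reactants: 19 (S)-5-(benzyloxy)-2-{3-[5-(benzyloxy)-7-methoxy-4-oxo-4H-chromen-6-yl]-4-methoxyphenyl}-7-methoxychroman-4-one; 20 [4-(benzyloxy)phenyl]boronic acid
Product: 21 (S)-5-(benzyloxy)-2-{3-[(S)-5-(benzyloxy)-2-[4-(benzyloxy)phenyl]-7-methoxy-4-oxochroman-6-yl]-4-methoxyphenyl}-7-methoxychroman-4-one
Conditions: Pd(OCOCF3)2 (10 mol%), (R)-t-BuPyOx (12 mol%), NH4PF6 (30 mol%), H2O (5 equiv), ClCH2CH2Cl, 60 °C
Reagents that add atoms: none
Why: Palladium-catalysed asymmetric conjugate addition of an arylboronic acid to a chromone (transmetalation, enantioselective insertion of C2''=C3'' into the Pd–aryl bond, protonolysis of the palladium enolate by water), in which the ligand alone should set C2'' as (S); the (R)-ligand is chosen because the (S)-ligand gives (R)-β-aryl ketones from cyclic enones by the same facial model, and the base-free medium leaves ring C alone.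

Step 14
Reactants: 21 (S)-5-(benzyloxy)-2-{3-[(S)-5-(benzyloxy)-2-[4-(benzyloxy)phenyl]-7-methoxy-4-oxochroman-6-yl]-4-methoxyphenyl}-7-methoxychroman-4-one
Product: 22 (2S)-5-hydroxy-2-{3-[(2S)-5-hydroxy-2-(4-hydroxyphenyl)-7-methoxy-4-oxo-3,4-dihydro-2H-chromen-6-yl]-4-methoxyphenyl}-7-methoxy-2,3-dihydro-4H-chromen-4-one
Conditions: H2 (1 atm), Pd/C (10 wt%), EtOAc/MeOH, rt
Reagents that add atoms: none
Why: Hydrogenolysis of the three aryl benzyl ethers under neutral conditions should leave the ketones, the benzylic C2–O and C2''–O bonds and both stereocenters untouched if stopped at full debenzylation.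

**Compound list**

1 | 5-methoxybenzene-1,3-diol | COc1cc(O)cc(O)c1 | starting material
2 | 2-iodo-5-methoxybenzene-1,3-diol | COc1cc(O)c(I)c(O)c1 | intermediate
3 | 3-(benzyloxy)-2-iodo-5-methoxyphenol | COc1cc(O)c(I)c(OCc2ccccc2)c1 | intermediate
4 | [3-(benzyloxy)-2-iodo-5-methoxyphenoxy]trimethylsilane | COc1cc(O[Si](C)(C)C)c(I)c(OCc2ccccc2)c1 | intermediate (not isolated)
5 | lithium 3-(benzyloxy)-5-methoxy-2-(trimethylsilyl)phenolate | COc1cc([O-])c([Si](C)(C)C)c(OCc2ccccc2)c1.[Li+] | intermediate (not isolated)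
6 | 3-(benzyloxy)-5-methoxy-2-(trimethylsilyl)phenyl trifluoromethanesulfonate | COc1cc(OCc2ccccc2)c([Si](C)(C)C)c(OS(=O)(=O)C(F)(F)F)c1 | intermediate
7 | 1-(3-bromo-4-methoxyphenyl)ethan-1-one | COc1ccc(C(C)=O)cc1Br | starting material
8 | methyl 3-(3-bromo-4-methoxyphenyl)-3-oxopropanoate | COC(=O)CC(=O)c1ccc(OC)c(Br)c1 | intermediate
9 | methyl (S)-3-(3-bromo-4-methoxyphenyl)-3-hydroxypropanoate | COC(=O)C[C@H](O)c1ccc(OC)c(Br)c1 | intermediate
10 | methyl (S)-3-hydroxy-3-[4-methoxy-3-(4,4,5,5-tetramethyl-1,3,2-dioxaborolan-2-yl)phenyl]propanoate | COC(=O)C[C@H](O)c1ccc(OC)c(B2OC(C)(C)C(C)(C)O2)c1 | intermediate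
11 | 1-(2,6-dihydroxy-4-methoxyphenyl)ethan-1-one | COc1cc(O)c(C(C)=O)c(O)c1 | starting material
12 | (E)-1-(2,6-dihydroxy-4-methoxyphenyl)-3-(dimethylamino)prop-2-en-1-one | COc1cc(O)c(C(=O)/C=C/N(C)C)c(O)c1 | intermediate (not isolated)
13 | 5-hydroxy-7-methoxy-4H-chromen-4-one | COc1cc(O)c2c(c1)occc2=O | intermediate
14 | 5-hydroxy-6-iodo-7-methoxy-4H-chromen-4-one | COc1cc2occc(=O)c2c(O)c1I | intermediate
15 | 5-(benzyloxy)-6-iodo-7-methoxy-4H-chromen-4-one | COc1cc2occc(=O)c2c(OCc2ccccc2)c1I | intermediate
16 | methyl (S)-3-{3-[5-(benzyloxy)-7-methoxy-4-oxo-4H-chromen-6-yl]-4-methoxyphenyl}-3-hydroxypropanoate | COC(=O)C[C@H](O)c1ccc(OC)c(-c2c(OC)cc3occc(=O)c3c2OCc2ccccc2)c1 | intermediate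
17 | methyl (S)-3-{3-[5-(benzyloxy)-7-methoxy-4-oxo-4H-chromen-6-yl]-4-methoxyphenyl}-3-[(trimethylsilyl)oxy]propanoate | COC(=O)C[C@H](O[Si](C)(C)C)c1ccc(OC)c(-c2c(OC)cc3occc(=O)c3c2OCc2ccccc2)c1 | intermediate
18 | 3-(benzyloxy)-5-methoxybenzyne (1,2-didehydro-3-(benzyloxy)-5-methoxybenzene) | COC1=CC#CC(OCc2ccccc2)=C1 | intermediate (not isolated)
19 | (S)-5-(benzyloxy)-2-{3-[5-(benzyloxy)-7-methoxy-4-oxo-4H-chromen-6-yl]-4-methoxyphenyl}-7-methoxychroman-4-one | COc1cc(OCc2ccccc2)c2c(c1)O[C@H](c1ccc(OC)c(-c3c(OC)cc4occc(=O)c4c3OCc3ccccc3)c1)CC2=O | intermediate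
20 | [4-(benzyloxy)phenyl]boronic acid | OB(O)c1ccc(OCc2ccccc2)cc1 | starting material
21 | (S)-5-(benzyloxy)-2-{3-[(S)-5-(benzyloxy)-2-[4-(benzyloxy)phenyl]-7-methoxy-4-oxochroman-6-yl]-4-methoxyphenyl}-7-methoxychroman-4-one | COc1cc(OCc2ccccc2)c2c(c1)O[C@H](c1ccc(OC)c(-c3c(OC)cc4c(c3OCc3ccccc3)C(=O)C[C@@H](c3ccc(OCc5ccccc5)cc3)O4)c1)CC2=O | intermediate
22 | (2S)-5-hydroxy-2-{3-[(2S)-5-hydroxy-2-(4-hydroxyphenyl)-7-methoxy-4-oxo-3,4-dihydro-2H-chromen-6-yl]-4-methoxyphenyl}-7-methoxy-2,3-dihydro-4H-chromen-4-one | COc1cc(O)c2c(c1)O[C@H](c1ccc(OC)c(-c3c(OC)cc4c(c3O)C(=O)C[C@@H](c3ccc(O)cc3)O4)c1)CC2=O | target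

**Count and risks**

Total step count: 14. Longest linear sequence: 8 steps (steps 4–6 or 7–9, then 10–14).

Steps most likely to fail:

1. Step 12 (proposed new method). The aryl anion may be protonated or otherwise intercepted before it reaches the ester, so that only the open aryl ether forms. The free alkoxide may also exchange with the methyl ester, and the basic oxy-anions may open ring F or epimerise C2 through ring opening of the new flavanone. The fallback uses known chemistry, sets out from 8 and comes back at 19. Keto ester 8 is reduced with the enantiomeric catalyst RuCl[(R,R)-TsDPEN](p-cymene) to methyl (R)-3-(3-bromo-4-methoxyphenyl)-3-hydroxypropanoate F1. Mitsunobu etherification with iodophenol 3 (PPh3, DIAD, toluene, 0 °C) inverts the carbinol and should give methyl (S)-3-[3-(benzyloxy)-2-iodo-5-methoxyphenoxy]-3-(3-bromo-4-methoxyphenyl)propanoate F2. Selective iodine–magnesium exchange (i-PrMgCl·LiCl, THF, −40 °C) and intramolecular acylation (Parham-type cyclization) should close ring C to (S)-5-(benzyloxy)-2-(3-bromo-4-methoxyphenyl)-7-methoxychroman-4-one F3. Miyaura borylation as in step 6 gives (S)-5-(benzyloxy)-7-methoxy-2-[4-methoxy-3-(4,4,5,5-tetramethyl-1,3,2-dioxaborolan-2-yl)phenyl]chroman-4-one F4, and Suzuki coupling with 15 as in step 10 gives 19.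

2. Step 13. Facial selectivity may be poor or reversed, or turnover may be slow on the large, polyfunctional chromone, with protodeboronation of the electron-rich boronic acid competing. The fallback sets out from 15 and comes back at 21. The same Pd(OCOCF3)2/(R)-t-BuPyOx addition of 20 is run on the simple iodochromone 15, the substrate closest to precedent, to give (S)-5-(benzyloxy)-2-[4-(benzyloxy)phenyl]-6-iodo-7-methoxychroman-4-one F5, whose enantiomeric purity could be raised by crystallisation. Suzuki coupling with 10 as in step 10 gives methyl (S)-3-{3-[(S)-5-(benzyloxy)-2-[4-(benzyloxy)phenyl]-7-methoxy-4-oxochroman-6-yl]-4-methoxyphenyl}-3-hydroxypropanoate F6. Silylation as in step 11 gives methyl (S)-3-{3-[(S)-5-(benzyloxy)-2-[4-(benzyloxy)phenyl]-7-methoxy-4-oxochroman-6-yl]-4-methoxyphenyl}-3-[(trimethylsilyl)oxy]propanoate F7. Annulation with 6 as in step 12, kept cold and short because a flavanone is then present, gives 21.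

3. Step 1. Iodination may go to C4 or proceed to polyiodination in this very electron-rich ring. The fallback sets out from 1 and comes back at 2. Diol 1 is converted into 1-methoxy-3,5-bis(methoxymethoxy)benzene F8 (MOMCl, i-Pr2NEt, CH2Cl2). Directed ortho-lithiation between the two OMOM groups (n-BuLi, THF, 0 °C) and quench with I2 gives 2-iodo-5-methoxy-1,3-bis(methoxymethoxy)benzene F9. Acidic methanolysis (HCl, MeOH, rt) then gives 2.

**Further compounds**

F1 | step 12 | methyl (R)-3-(3-bromo-4-methoxyphenyl)-3-hydroxypropanoate | COC(=O)C[C@@H](O)c1ccc(OC)c(Br)c1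
F2 | step 12 | methyl (S)-3-[3-(benzyloxy)-2-iodo-5-methoxyphenoxy]-3-(3-bromo-4-methoxyphenyl)propanoate | COC(=O)C[C@H](Oc1cc(OC)cc(OCc2ccccc2)c1I)c1ccc(OC)c(Br)c1
F3 | step 12 | (S)-5-(benzyloxy)-2-(3-bromo-4-methoxyphenyl)-7-methoxychroman-4-one | COc1cc(OCc2ccccc2)c2c(c1)O[C@H](c1ccc(OC)c(Br)c1)CC2=O
F4 | step 12 | (S)-5-(benzyloxy)-7-methoxy-2-[4-methoxy-3-(4,4,5,5-tetramethyl-1,3,2-dioxaborolan-2-yl)phenyl]chroman-4-one | COc1cc(OCc2ccccc2)c2c(c1)O[C@H](c1ccc(OC)c(B3OC(C)(C)C(C)(C)O3)c1)CC2=O
F5 | step 13 | (S)-5-(benzyloxy)-2-[4-(benzyloxy)phenyl]-6-iodo-7-methoxychroman-4-one | COc1cc2c(c(OCc3ccccc3)c1I)C(=O)C[C@@H](c1ccc(OCc3ccccc3)cc1)O2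
F6 | step 13 | methyl (S)-3-{3-[(S)-5-(benzyloxy)-2-[4-(benzyloxy)phenyl]-7-methoxy-4-oxochroman-6-yl]-4-methoxyphenyl}-3-hydroxypropanoate | COC(=O)C[C@H](O)c1ccc(OC)c(-c2c(OC)cc3c(c2OCc2ccccc2)C(=O)C[C@@H](c2ccc(OCc4ccccc4)cc2)O3)c1
F7 | step 13 | methyl (S)-3-{3-[(S)-5-(benzyloxy)-2-[4-(benzyloxy)phenyl]-7-methoxy-4-oxochroman-6-yl]-4-methoxyphenyl}-3-[(trimethylsilyl)oxy]propanoate | COC(=O)C[C@H](O[Si](C)(C)C)c1ccc(OC)c(-c2c(OC)cc3c(c2OCc2ccccc2)C(=O)C[C@@H](c2ccc(OCc4ccccc4)cc2)O3)c1
F8 | step 1 | 1-methoxy-3,5-bis(methoxymethoxy)benzene | COCOc1cc(OC)cc(OCOC)c1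
F9 | step 1 | 2-iodo-5-methoxy-1,3-bis(methoxymethoxy)benzene | COCOc1cc(OC)cc(OCOC)c1I
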